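The route cuts the C2–C1′ bond between ring C and the chromene unit (rings B/D), not the O1–C2 or Cα–Cβ bond of a chalcone. C2 is benzylic and β to the C4 ketone, so it epimerises whenever O1–C2 can open. It is therefore made last, by an irreversible, enantioselective rhodium-catalysed 1,4-addition of 2,2-dimethylchromen-6-ylboronic acid to C2 of a flat, achiral 7-silyloxy-8-prenylchromone. This single operation joins the two bicyclic halves and sets the only stereocentre. The C8 prenyl group, which sits ortho to O7, is placed beforehand by aromatic Claisen rearrangement of the 7-O-(1,1-dimethylallyl)chromone.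

Key step: step 6

Assumption: the (S,S)-diene ligand is taken to deliver the aryl group to the Re face of C2, as it does at the β-carbon of six-membered cyclic enones; should the sense be opposite, the equally available (R,R)-ligand is used and nothing else changes.

Step 1
Reactants: 1 7-hydroxy-4H-chromen-4-one; 2 3-chloro-3-methylbut-1-yne
Product: 3 7-[(2-methylbut-3-yn-2-yl)oxy]-4H-chromen-4-one
Conditions: K2CO3, KI (cat.), acetone, reflux
Reagents that add atoms: none
Why: Williamson-type O-alkylation in which the tertiary propargylic chloride ionises under base and is captured at the acidic 7-phenoxide oxygen, as is routine for 7-hydroxycoumarins and 7-hydroxyflavones, while the chromone ring tolerates dry carbonate.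

Step 2
Reactants: 3 7-[(2-methylbut-3-yn-2-yl)oxy]-4H-chromen-4-one
Product: 4 7-[(2-methylbut-3-en-2-yl)oxy]-4H-chromen-4-one
Conditions: H2 (1 atm), Lindlar catalyst (Pd/CaCO3, Pb-poisoned), quinoline, EtOAc, rt, stopped after one equivalent of H2
Reagents that add atoms: none
Why: Lindlar semihydrogenation, in which the poisoned palladium surface should reduce the terminal alkyne to the vinyl group well before it touches the vinylogous-ester C2=C3 bond of the chromone.

Step 3
Reactants: 4 7-[(2-methylbut-3-en-2-yl)oxy]-4H-chromen-4-one
Product: 6 7-hydroxy-8-(3-methylbut-2-en-1-yl)-4H-chromen-4-one, via ortho-dienone 5 (not isolated)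
Conditions: PhNEt2, 130–150 °C, argon
Reagents that add atoms: none
Why: Aromatic Claisen rearrangement ([3,3]) with allyl inversion turns the 1,1-dimethylallyl ether into the 3,3-dimethylallyl group, C8 being favoured over C6 because the C7–C8 bond carries the higher double-bond character in 7-oxygenated benzopyranones, and dienone 5 tautomerises to the phenol; no stereocentre persists.

Step 4
Reactants: 6 7-hydroxy-8-(3-methylbut-2-en-1-yl)-4H-chromen-4-one
Product: 7 8-(3-methylbut-2-en-1-yl)-7-[(triisopropylsilyl)oxy]-4H-chromen-4-one
Conditions: TIPSCl, imidazole, DMF, rt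
Reagents that add atoms: triisopropylsilyl chloride, CC(C)[Si](Cl)(C(C)C)C(C)C
Why: Standard imidazole-promoted O-silylation masks the acidic phenol with a group that resists the mildly basic aqueous medium of step 6 and leaves under buffered fluoride.

Step 5
Reactants: 8 6-bromo-2,2-dimethyl-2H-chromene
Product: 11 (2,2-dimethyl-2H-chromen-6-yl)boronic acid, via aryllithium 9 (not isolated), via lithium aryltriisopropoxyborate 10 (not isolated)
Conditions: n-BuLi, THF, −78 °C; B(OiPr)3, −78 °C to rt; 1 M HCl, 0 °C
Reagents that add atoms: triisopropyl borate, CC(C)OB(OC(C)C)OC(C)C; water, O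
Why: Bromine–lithium exchange followed by borate trapping and hydrolysis is the standard route to arylboronic acids, and the chromene olefin and ether are inert to n-BuLi at −78 °C and to a brief cold dilute-acid work-up.

Step 6
Reactants: 7 8-(3-methylbut-2-en-1-yl)-7-[(triisopropylsilyl)oxy]-4H-chromen-4-one; 11 (2,2-dimethyl-2H-chromen-6-yl)boronic acid
Product: 12 (2S)-2-(2,2-dimethyl-2H-chromen-6-yl)-8-(3-methylbut-2-en-1-yl)-7-[(triisopropylsilyl)oxy]-2,3-dihydro-4H-chromen-4-one
Conditions: [RhCl(C2H4)2]2 (cat.), (S,S)-Ph-bod* = (1S,4S)-2,5-diphenylbicyclo[2.2.2]octa-2,5-diene (cat.), K3PO4 (substoichiometric), excess 11, toluene/H2O, 40–60 °C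
Reagents that add atoms: none
Why: Transmetalation of 11 to the Rh(I)–OH/diene complex gives an aryl–Rh(I) species, the C2=C3 bond of 7 binds and inserts so that aryl goes to C2 and rhodium to C3 as an oxa-π-allyl enolate, and water protonates C3 and regenerates Rh–OH, the closest known reaction type being the Hayashi–Miyaura 1,4-addition of arylboronic acids to cyclic enones and 4-chromones. No ring is closed: the step forms only the C2–C1′ σ-bond and so joins the A/C bicycle to the B/D bicycle. The one new stereocentre, C2, is controlled by the C2-symmetric diene alone, whose phenyl groups leave open only the orientation in which the chromone offers its C2 Re face to the aryl–Rh bond, which gives (2S). The step needs chemoselectivity among three C=C bonds, and only the carbonyl-conjugated C2=C3 bond is polarised enough to insert, whereas the trisubstituted prenyl and the cis-disubstituted chromene olefins are unactivated and should not carbometalate. Insertion and protonolysis are irreversible and the biphasic medium is nearly neutral, so O1–C2 is never opened, the chalcone manifold that racemises flavanones is not entered, and 1,2-addition to the product ketone is held back. The TIPS ether prevents formation of the 7-phenoxide, which would turn the acceptor into an unreactive vinylogous carboxylate.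

Step 7
Reactants: 12 (2S)-2-(2,2-dimethyl-2H-chromen-6-yl)-8-(3-methylbut-2-en-1-yl)-7-[(triisopropylsilyl)oxy]-2,3-dihydro-4H-chromen-4-one
Product: 13 (2S)-7-hydroxy-2-(2,2-dimethyl-2H-chromen-6-yl)-8-(3-methylbut-2-en-1-yl)-2,3-dihydro-4H-chromen-4-one (CNP0156801.1)
Conditions: TBAF, AcOH (1:1), THF, 0 °C
Reagents that add atoms: none
Why: Fluoride-mediated desilylation is driven by Si–F bond formation, and the acetic acid buffer keeps enolate formation and hence retro-oxa-Michael opening at C2 suppressed, while the prenyl and chromene olefins see neither acid nor oxidant.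

Compound list
1 | 7-hydroxy-4H-chromen-4-one | O=c1ccoc2cc(O)ccc12 | starting material
2 | 3-chloro-3-methylbut-1-yne | CC(C)(Cl)C#C | starting material
3 | 7-[(2-methylbut-3-yn-2-yl)oxy]-4H-chromen-4-one | C#CC(C)(C)Oc1ccc2c(c1)occc2=O | intermediate
4 | 7-[(2-methylbut-3-en-2-yl)oxy]-4H-chromen-4-one | C=CC(C)(C)Oc1ccc2c(c1)occc2=O | intermediate
5 | 8-(3-methylbut-2-en-1-yl)-8H-chromene-4,7-dione (ortho-dienone, transient, racemic) | CC(C)=CCC1C(=O)C=CC2=C1OC=CC2=O | intermediate
6 | 7-hydroxy-8-(3-methylbut-2-en-1-yl)-4H-chromen-4-one | CC(C)=CCc1c(O)ccc2c1occc2=O | intermediate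
7 | 8-(3-methylbut-2-en-1-yl)-7-[(triisopropylsilyl)oxy]-4H-chromen-4-one | CC(C)=CCc1c(O[Si](C(C)C)(C(C)C)C(C)C)ccc2c1occc2=O | intermediate
8 | 6-bromo-2,2-dimethyl-2H-chromene | Brc1ccc2OC(C)(C)C=Cc2c1 | starting material
9 | (2,2-dimethyl-2H-chromen-6-yl)lithium | [Li]c1ccc2OC(C)(C)C=Cc2c1 | intermediate
10 | lithium (2,2-dimethyl-2H-chromen-6-yl)triisopropoxyborate | [Li+].CC(C)O[B-](OC(C)C)(OC(C)C)c1ccc2OC(C)(C)C=Cc2c1 | intermediate
11 | (2,2-dimethyl-2H-chromen-6-yl)boronic acid | OB(O)c1ccc2OC(C)(C)C=Cc2c1 | intermediate
12 | (2S)-2-(2,2-dimethyl-2H-chromen-6-yl)-8-(3-methylbut-2-en-1-yl)-7-[(triisopropylsilyl)oxy]-2,3-dihydro-4H-chromen-4-one | CC(C)=CCc1c(O[Si](C(C)C)(C(C)C)C(C)C)ccc2c1O[C@H](c1ccc3c(c1)C=CC(C)(C)O3)CC2=O | intermediate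
13 | (2S)-7-hydroxy-2-(2,2-dimethyl-2H-chromen-6-yl)-8-(3-methylbut-2-en-1-yl)-2,3-dihydro-4H-chromen-4-one | CC(C)=CCc1c(O)ccc2c1O[C@H](c1ccc3c(c1)C=CC(C)(C)O3)CC2=O | target

Total step count: 7. Longest linear sequence: 6 (steps 1, 2, 3, 4, 6, 7).

Steps most likely to fail

Step 6.
- What may go wrong: insertion into the vinylogous-ester C2=C3 bond may be slow next to protodeboronation of the electron-rich boronic acid. Facial discrimination may be incomplete beside the C8 substituent. Configuration may also erode through base-induced ring opening over a long reaction time.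
- Fallback, setting out from 7 and 11 and coming back at 12: stereocontrol is moved from C–C bond formation to a kinetic resolution. The two partners are joined without a chiral ligand ([Rh(OH)(cod)]2, dioxane/H2O) to the racemic 7-O-TIPS flavanone F1.
- F1 is then submitted to asymmetric transfer hydrogenation (RuCl(p-cymene)[(R,R)-TsDPEN], HCO2H/Et3N, EtOAc, rt) run to about half conversion. The (2R)-ketone is matched with the catalyst and should be reduced to the (2R,4R)-cis-flavan-4-ol F2. The (2S)-ketone 12 should remain and is separated by chromatography.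

Step 3.
- What may go wrong: migration to C6 may compete, onward Cope-type migration may set in on overheating, and the tertiary allyl group may be lost by elimination.
- Fallback, setting out from 1 and coming back at 7: the C8–C1″ bond is made by cross-coupling instead of by a sigmatropic shift. Electrophilic iodination of 1 (NIS, DMF, rt), directed to C8 by the same bond fixation, should give 7-hydroxy-8-iodo-4H-chromen-4-one F3.
- Silylation (TIPSCl, imidazole, DMF) should give 8-iodo-7-[(triisopropylsilyl)oxy]-4H-chromen-4-one F4. Stille coupling with tributyl(3-methylbut-2-en-1-yl)stannane (Pd(PPh3)4, DMF, 80–90 °C) should then deliver 7 with the linear prenyl group.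

Step 1.
- What may go wrong: O-alkylation of the weakly nucleophilic, delocalised phenoxide may be slow while chloride 2 is consumed by elimination.
- Fallback, setting out from 1 and coming back at 4: a Tsuji–Trost O-allylation with tert-butyl 2-methylbut-3-en-2-yl carbonate (Pd(PPh3)4, THF, 0 °C) is used. The phenoxide attacks the more substituted terminus of the 1,1-dimethyl-π-allylpalladium cation under kinetic control.
- This should give 4 directly and makes alkyne 3 and the semihydrogenation unnecessary. The detour forms no compound outside the list (F0).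

Further compounds
F1 | step 6 | rac-2-(2,2-dimethyl-2H-chromen-6-yl)-8-(3-methylbut-2-en-1-yl)-7-[(triisopropylsilyl)oxy]-2,3-dihydro-4H-chromen-4-one | CC(C)=CCc1c(O[Si](C(C)C)(C(C)C)C(C)C)ccc2c1OC(c1ccc3c(c1)C=CC(C)(C)O3)CC2=O
F2 | step 6 | (2R,4R)-2-(2,2-dimethyl-2H-chromen-6-yl)-8-(3-methylbut-2-en-1-yl)-7-[(triisopropylsilyl)oxy]chroman-4-ol | CC(C)=CCc1c(O[Si](C(C)C)(C(C)C)C(C)C)ccc2c1O[C@@H](c1ccc3c(c1)C=CC(C)(C)O3)C[C@H]2O
F3 | step 3 | 7-hydroxy-8-iodo-4H-chromen-4-one | O=c1ccoc2c(I)c(O)ccc12
F4 | step 3 | 8-iodo-7-[(triisopropylsilyl)oxy]-4H-chromen-4-one | CC(C)[Si](Oc1ccc2c(c1I)occc2=O)(C(C)C)C(C)C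
F0 | step 1 | none | none
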